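Assumption: the side chain is read from the SMILES as (16E)-nonadec-16-en-1-yl (fifteen CH2 groups between C-5 and the alkene); ring numbering is C-1 = C=O, C-4 = CH–OH, C-5 = C(OH)(chain).

**Retrosynthetic overview**
1. Target 24 ⇐ MOM ether 22; the only ring is closed last, by ring-closing metathesis of the acyclic dienone 21 (C-2=C-3).
2. 21 ⇐ α-MOM-oxy ketone 18 + silyl dienol ether 19: a chelate-controlled Mukaiyama aldol makes C-5–C-6 and sets C-5 from C-4.
3. 18 ⇐ 17 ⇐ aldehyde 10 + allyl MOM ether 12: the key C-4–C-5 bond comes from Brown γ-alkoxyallylboration. Metalated 12 is an α-oxyallyl carbanion (acrolein with reversed polarity at C-1), so two carbinol carbons are joined and C-4 is set by the reagent; the C-5 carbinol is then oxidised away.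
4. 10 ⇐ nitrile 8 ⇐ bromide 5 ⇐ bromide 2 + dibromide 3 (Cu-catalysed sp3–sp3 coupling, then cyanomethylation).

**Route**

Step 1
Reactants: 1 (E)-hex-3-en-1-ol
Product: 2 (E)-1-bromohex-3-ene
Conditions: PBr3, pyridine (cat.), Et2O, 0 °C → rt
Reagents that add atoms: phosphorus tribromide, BrP(Br)Br
Why: SN2 bromination of the primary alcohol via its phosphite ester leaves the remote E-alkene untouched.

Step 2
Reactants: 2 (E)-1-bromohex-3-ene; 3 1,12-dibromododecane
Product: 5 (E)-18-bromooctadec-3-ene, via hexenylmagnesium bromide 4 (not isolated)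
Conditions: Mg, THF, rt; then 3 (3 equiv), Li2CuCl4 (2 mol %), THF, −10 → 0 °C
Reagents that add atoms: none
Why: Kochi-type Li2CuCl4-catalysed coupling of a primary Grignard reagent with a primary bromide; excess dibromide gives mono-coupling and the E geometry is retained.

Step 3
Reactants: 5 (E)-18-bromooctadec-3-ene; 6 acetonitrile
Product: 8 (17E)-icos-17-enenitrile, via cyanomethyllithium 7 (not isolated)
Conditions: nBuLi, 6 (3 equiv), THF, −78 °C; then 5, −78 °C → rt
Reagents that add atoms: none
Why: SN2 alkylation of the nitrile-stabilised carbanion by the primary bromide adds the two carbons that bring the chain to C20, with excess anion suppressing dialkylation.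

Step 4
Reactants: 8 (17E)-icos-17-enenitrile
Product: 10 (17E)-icos-17-enal, via N-aluminio imine 9 (not isolated)
Conditions: iBu2AlH, CH2Cl2, −78 °C; then 1 M aq. HCl, 0 °C
Reagents that add atoms: water, O
Why: Partial hydride reduction of the nitrile stops at the N-aluminio imine, which hydrolyses to the aldehyde on acidic work-up.

Step 5
Reactants: 11 prop-2-en-1-ol
Product: 12 3-(methoxymethoxy)prop-1-ene
Conditions: MOMCl, iPr2NEt, CH2Cl2, 0 °C → rt
Reagents that add atoms: chloromethyl methyl ether, COCCl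
Why: O-alkylation of the alcohol (MOM protection) gives the ether that is later metalated and that serves as the chelating group.

Step 6
Reactants: 12 3-(methoxymethoxy)prop-1-ene; 13 (+)-B-methoxydiisopinocampheylborane (from (−)-α-pinene); 10 (17E)-icos-17-enal
Product: 17 (3S,4S,20E)-3-(methoxymethoxy)tricosa-1,20-dien-4-ol, via allyllithium 14 (not isolated), via allylborane 15 (not isolated), via borinate ester 16 (not isolated)
Conditions: sBuLi, THF, −78 °C; 13, −78 °C; BF3·OEt2, −78 °C; 10, −78 °C, 3 h; then NaOH, H2O2, rt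
Reagents that add atoms: none
Why: Brown asymmetric γ-alkoxyallylboration: the lithiated allyl ether (an α-oxyallyl carbanion, i.e. acrolein with reversed polarity) becomes the (Z)-γ-alkoxyallylborane, which bonds through its oxygen-bearing carbon in a chair Zimmerman–Traxler transition state, giving the syn adduct by Re-face attack under control of the (−)-α-pinene-derived ligands (3S,4S).

Step 7
Reactants: 17 (3S,4S,20E)-3-(methoxymethoxy)tricosa-1,20-dien-4-ol
Product: 18 (3S,20E)-3-(methoxymethoxy)tricosa-1,20-dien-4-one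
Conditions: Dess–Martin periodinane, NaHCO3, CH2Cl2, 0 °C
Reagents that add atoms: none
Why: Buffered Dess–Martin oxidation converts the carbinol into the ketone without epimerising or conjugating the acidic C-3 centre, which is kept as the only stereocentre.

Step 8
Reactants: 18 (3S,20E)-3-(methoxymethoxy)tricosa-1,20-dien-4-one; 19 2-(trimethylsilyloxy)buta-1,3-diene
Product: 21 (5S,6S)-5-hydroxy-6-(methoxymethoxy)-5-[(16E)-nonadec-16-en-1-yl]octa-1,7-dien-3-one, via titanium aldolate 20 (not isolated)
Conditions: TiCl4 (1.1 equiv), CH2Cl2, −78 °C; then 19 (1.3 equiv), −78 °C; aq. NaHCO3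
Reagents that add atoms: none
Why: Mukaiyama aldol addition under Cram-chelate control: TiCl4 bridges the ketone and MOM oxygens and the enol silane attacks the face opposite the vinyl group, setting the tertiary carbinol as 5S and giving the vinyl ketone directly.

Step 9
Reactants: 21 (5S,6S)-5-hydroxy-6-(methoxymethoxy)-5-[(16E)-nonadec-16-en-1-yl]octa-1,7-dien-3-one
Product: 22 (4S,5S)-5-hydroxy-4-(methoxymethoxy)-5-[(16E)-nonadec-16-en-1-yl]cyclohex-2-en-1-one
Conditions: second-generation Hoveyda–Grubbs catalyst (5 mol %), CH2Cl2 (5 mM), 40 °C, 2 h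
Reagents that add atoms: none
Why: Ring-closing metathesis of the two terminal alkenes forms the six-membered enone much faster than the remote internal E-alkene can react, and no stereocentre is touched.

Step 10
Reactants: 22 (4S,5S)-5-hydroxy-4-(methoxymethoxy)-5-[(16E)-nonadec-16-en-1-yl]cyclohex-2-en-1-one
Product: 24 (4S,5S)-4,5-dihydroxy-5-[(16E)-nonadec-16-en-1-yl]cyclohex-2-en-1-one, via bromomethyl ether 23 (not isolated)
Conditions: Me2BBr (3 equiv), CH2Cl2, −78 °C, 1 h; then THF/aq. NaHCO3, 0 °C
Reagents that add atoms: none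
Why: Guindon acetal cleavage with Me2BBr at −78 °C removes the MOM group through a bromomethyl ether that hydrolyses on work-up, avoiding the protic acid that would dehydrate and aromatise the β-hydroxy enone.

**Compound list**
1 | (E)-hex-3-en-1-ol | CC/C=C/CCO | starting material
2 | (E)-1-bromohex-3-ene | CC/C=C/CCBr | intermediate
3 | 1,12-dibromododecane | BrCCCCCCCCCCCCBr | starting material
4 | (E)-hex-3-en-1-ylmagnesium bromide | CC/C=C/CC[Mg]Br | intermediate
5 | (E)-18-bromooctadec-3-ene | CC/C=C/CCCCCCCCCCCCCCBr | intermediate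
6 | acetonitrile | CC#N | starting material
7 | cyanomethyllithium | [Li]CC#N | intermediate
8 | (17E)-icos-17-enenitrile | CC/C=C/CCCCCCCCCCCCCCCC#N | intermediate
9 | N-(diisobutylalumanyl) imine of (17E)-icos-17-enal | CC/C=C/CCCCCCCCCCCCCCCC=N[Al](CC(C)C)CC(C)C | intermediate
10 | (17E)-icos-17-enal | CC/C=C/CCCCCCCCCCCCCCCC=O | intermediate
11 | prop-2-en-1-ol | C=CCO | starting material
12 | 3-(methoxymethoxy)prop-1-ene | C=CCOCOC | intermediate
13 | (+)-B-methoxydiisopinocampheylborane (isopinocampheyl groups from (−)-α-pinene) | COB([C@H]1C[C@H]2C[C@@H]([C@@H]1C)C2(C)C)[C@H]1C[C@H]2C[C@@H]([C@@H]1C)C2(C)C | starting material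
14 | [(2Z)-3-(methoxymethoxy)prop-2-en-1-yl]lithium | [Li]C/C=C\OCOC | intermediate
15 | [(2Z)-3-(methoxymethoxy)prop-2-en-1-yl]diisopinocampheylborane | COCO/C=C\CB([C@H]1C[C@H]2C[C@@H]([C@@H]1C)C2(C)C)[C@H]1C[C@H]2C[C@@H]([C@@H]1C)C2(C)C | intermediate
16 | diisopinocampheylborinate ester of 17 | CC/C=C/CCCCCCCCCCCCCCC[C@H](OB([C@H]1C[C@H]2C[C@@H]([C@@H]1C)C2(C)C)[C@H]1C[C@H]2C[C@@H]([C@@H]1C)C2(C)C)[C@@H](OCOC)C=C | intermediate
17 | (3S,4S,20E)-3-(methoxymethoxy)tricosa-1,20-dien-4-ol | CC/C=C/CCCCCCCCCCCCCCC[C@H](O)[C@@H](OCOC)C=C | intermediate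
18 | (3S,20E)-3-(methoxymethoxy)tricosa-1,20-dien-4-one | CC/C=C/CCCCCCCCCCCCCCCC(=O)[C@@H](OCOC)C=C | intermediate
19 | 2-(trimethylsilyloxy)buta-1,3-diene | C=CC(=C)O[Si](C)(C)C | starting material
20 | trichlorotitanium alkoxide (chelated aldolate) of 21 | CC/C=C/CCCCCCCCCCCCCCC[C@](O[Ti](Cl)(Cl)Cl)(CC(=O)C=C)[C@@H](OCOC)C=C | intermediate
21 | (5S,6S)-5-hydroxy-6-(methoxymethoxy)-5-[(16E)-nonadec-16-en-1-yl]octa-1,7-dien-3-one | CC/C=C/CCCCCCCCCCCCCCC[C@](O)(CC(=O)C=C)[C@@H](OCOC)C=C | intermediate
22 | (4S,5S)-5-hydroxy-4-(methoxymethoxy)-5-[(16E)-nonadec-16-en-1-yl]cyclohex-2-en-1-one | CC/C=C/CCCCCCCCCCCCCCC[C@]1(O)CC(=O)C=C[C@@H]1OCOC | intermediate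
23 | (4S,5S)-4-(bromomethoxy)-5-hydroxy-5-[(16E)-nonadec-16-en-1-yl]cyclohex-2-en-1-one | CC/C=C/CCCCCCCCCCCCCCC[C@]1(O)CC(=O)C=C[C@@H]1OCBr | intermediate
24 | (4S,5S)-4,5-dihydroxy-5-[(16E)-nonadec-16-en-1-yl]cyclohex-2-en-1-one | CC/C=C/CCCCCCCCCCCCCCC[C@]1(O)CC(=O)C=C[C@@H]1O | target

**Count**
Total steps: 10. Longest linear sequence: 9 (steps 1, 2, 3, 4, 6, 7, 8, 9, 10); step 5 is a one-step side branch.

**Steps most likely to fail, with fallbacks**

Step 8 (aldol addition to a ketone; the MOM ether must survive TiCl4, and the vinyl ketone product can react further). The fallback sets out from 18 and returns at 21. Ketone 18 is treated with the zinc enolate made from 2-bromo-N-methoxy-N-methylacetamide and Zn dust in THF (Reformatsky addition). This reagent is non-basic, so the acidic C-3 hydrogen is safe, and the zinc chelate of the α-MOM-oxy ketone directs the same facial attack. The product is the Weinreb amide (3S,4S)-3-hydroxy-N-methoxy-4-(methoxymethoxy)-N-methyl-3-[(16E)-nonadec-16-en-1-yl]hex-5-enamide F1. Excess vinylmagnesium bromide (THF, −78 → 0 °C) then converts F1 into vinyl ketone 21.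

Step 9 (the second-generation catalyst may also engage the chain alkene, eroding E purity or truncating the chain). The fallback sets out from 21 and returns at 22. Luche reduction (NaBH4, CeCl3·7H2O, MeOH, −78 °C) turns the vinyl ketone into the bis-allylic dienediol (5S,6S)-6-(methoxymethoxy)-5-[(16E)-nonadec-16-en-1-yl]octa-1,7-diene-3,5-diol F2, a mixture of C-3 epimers that does not matter. Ring closure with first-generation Grubbs catalyst, which leaves unstrained internal dialkyl alkenes alone, gives (1S,6S)-6-(methoxymethoxy)-1-[(16E)-nonadec-16-en-1-yl]cyclohex-4-ene-1,3-diol F3. MnO2 in CH2Cl2 then oxidises its only secondary allylic alcohol to enone 22.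

Step 10 (the target dehydrates and aromatises easily, so any deprotection on the finished ring is delicate). The fallback sets out from 18 and returns at 24, with no deprotection on the ring. Me2BBr at −78 °C followed by aqueous NaHCO3 cleaves the MOM ether of the robust ketone 18 to give (3S,20E)-3-hydroxytricosa-1,20-dien-4-one F4. The TiCl4-mediated addition of 19 is then run on F4, whose free hydroxyl forms a titanium alkoxide chelate that gives the same facial control. The resulting diol (5S,6S)-5,6-dihydroxy-5-[(16E)-nonadec-16-en-1-yl]octa-1,7-dien-3-one F5 is closed by ring-closing metathesis under neutral conditions straight to 24.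

**Further compounds**
F1 | step 8 | (3S,4S)-3-hydroxy-N-methoxy-4-(methoxymethoxy)-N-methyl-3-[(16E)-nonadec-16-en-1-yl]hex-5-enamide | CC/C=C/CCCCCCCCCCCCCCC[C@](O)(CC(=O)N(C)OC)[C@@H](OCOC)C=C
F2 | step 9 | (5S,6S)-6-(methoxymethoxy)-5-[(16E)-nonadec-16-en-1-yl]octa-1,7-diene-3,5-diol (C-3 epimers) | CC/C=C/CCCCCCCCCCCCCCC[C@](O)(CC(O)C=C)[C@@H](OCOC)C=C
F3 | step 9 | (1S,6S)-6-(methoxymethoxy)-1-[(16E)-nonadec-16-en-1-yl]cyclohex-4-ene-1,3-diol (C-3 epimers) | CC/C=C/CCCCCCCCCCCCCCC[C@]1(O)CC(O)C=C[C@@H]1OCOC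
F4 | step 10 | (3S,20E)-3-hydroxytricosa-1,20-dien-4-one | CC/C=C/CCCCCCCCCCCCCCCC(=O)[C@@H](O)C=C
F5 | step 10 | (5S,6S)-5,6-dihydroxy-5-[(16E)-nonadec-16-en-1-yl]octa-1,7-dien-3-one | CC/C=C/CCCCCCCCCCCCCCC[C@](O)(CC(=O)C=C)[C@@H](O)C=C
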